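A direct plan would build the arene the biomimetic way: two polyanion Claisen acylations would give methyl 3,5,7-trioxotriacontanoate (A1), and aldol closure with aromatisation of A1 would give methyl 2,4-dihydroxy-6-tricosylbenzoate (A2).
Methylation of A2 would give methyl 2,4-dimethoxy-6-tricosylbenzoate (A3), and the ester of A3 would then be traded for the hydroxyl: reduction to (2,4-dimethoxy-6-tricosylphenyl)methanol (A4), oxidation of A4 to 2,4-dimethoxy-6-tricosylbenzaldehyde (A5), a Dakin-type Baeyer–Villiger shift of A5 to 2,4-dimethoxy-6-tricosylphenyl formate (A6), and methanolysis of A6 to the target.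
Its weak points would be:
- the ester-to-hydroxyl exchange from A3 through A4, A5 and A6: reduction, oxidation, Baeyer–Villiger shift and cleavage build nothing, on a carbon put in only to be cut out;
- the aldol ring closure of A1 to A2: it must win over Claisen, pyrone and alternative aldol closures of a labile polyketone, with only the base as control;
- the run-up to A1: two acylations that each consume a twofold excess of polyanion and LiN(iPr)2 to reach an unstable chain that cannot be purified.

**Retrosynthetic overview**
The target is cut at two neighbouring bonds of its only ring: C6–C1′ (ring to tricosyl chain) and C1–O (the phenol oxygen), the centre of the C2(OMe)–C1(OH)–C6(tricosyl) triad.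
Both bonds are made in one flask on 3,5-dimethoxybenzyne: the methoxy group beside the triple bond (the future C2–OMe) sends the tricosyl carbanion to C6 and returns the metal to C1, where borylation and oxidation turn it into OH.
The ring is bought with both methoxy groups in place, so no ring is closed, no polyketone is handled and no carboxyl placeholder is carried; the only other work is turning 1-tricosanol into its lithium reagent.

Key step: step 3

Assumption: 1-tricosanol is taken as the commercial C23 source and 1-fluoro-3,5-dimethoxybenzene as the commercial arene; if 1-bromotricosane is bought, step 1 falls away.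

**Step 1**
Reactants: 1 1-tricosanol
Product: 2 1-bromotricosane
Conditions: PPh3 (1.3 equiv), CBr4 (1.3 equiv), CH2Cl2/THF, 0 → 35 °C; filtration through silica with hexane
Reagents that add atoms: carbon tetrabromide, BrC(Br)(Br)Br
Why: Appel reaction, an SN2 displacement of the alkoxyphosphonium ion by bromide at an unhindered primary carbon with no other functional group present.

**Step 2**
Reactants: 2 1-bromotricosane
Product: 3 tricosyllithium (ether solution, titrated and used promptly)
Conditions: Li wire (2.5 equiv, 1% Na), Et2O, Ar, slow addition of 2 at 0 → 15 °C; filtration under Ar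
Reagents that add atoms: lithium, [Li]
Why: Reductive lithiation of a primary alkyl bromide by lithium metal, the classical preparation of n-alkyllithiums, with slow addition and low temperature holding back Wurtz coupling.

**Step 3**
Reactants: 4 1-fluoro-3,5-dimethoxybenzene; 3 tricosyllithium
Product: 9 2,4-dimethoxy-6-tricosylphenol, via 2-fluoroaryllithium 5 (not isolated), via 3,5-dimethoxybenzyne 6 (not isolated), via 6-tricosylaryllithium 7 (not isolated), via dimethyl arylboronate 8 (not isolated)
Conditions: 4 (1.0 equiv), n-BuLi (0.97 equiv), THF, −78 °C; 3 (1.4 equiv in Et2O), −78 → 0 °C; B(OMe)3 (4 equiv), −78 °C → rt; AcOH, 30% H2O2, 0 °C → rt; aq. Na2S2O3; chromatography (surplus chain returns as 1)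
Reagents that add atoms: hydrogen peroxide, OO (the phenol oxygen of 9); trimethyl borate, COB(OC)OC (boron and methoxy groups of intermediate 8 only); n-butyllithium, [Li]CCCC (lithium of intermediate 5 only)
Why: n-BuLi removes H-2 of 4, the proton between fluorine (the strongest inductive acidifier) and a coordinating methoxy group, and aryllithium 5 loses LiF above about −50 °C to give aryne 6. Tricosyllithium then adds to the aryne carbon that had carried fluorine, because the methoxy group beside the triple bond withdraws through the sigma frame, distorts the aryne so that the remote carbon is the more electrophilic one, shields the near carbon, and stabilises the new carbanion beside it inductively and by O–Li contact; the second methoxy group, para to that carbanion, has almost no say. Aryllithium 7 therefore holds lithium at the future C1 between OMe and the chain, and borylation followed by the boron-to-oxygen 1,2-shift with hydrogen peroxide puts the hydroxyl on exactly that carbon. The closest known reaction type is the carbolithiation of 3-methoxybenzynes by n-alkyllithiums with electrophilic trapping of the ortho-methoxy aryllithium (a three-component aryne coupling), joined to the borylation–oxidation of aryl organometallics to phenols. No ring is closed and no stereocentre is formed. The step needs lithiation at C2 and not at C4, the alkyllithium and not an aryllithium as the nucleophile, and no over-oxidation of the electron-rich phenol: H-2 is the most acidic ring proton and its anion is drained irreversibly by loss of LiF whereas a C4 anion has no ortho leaving group, the unhindered primary alkyllithium is in excess over the doubly ortho-substituted aryllithiums, and the peroxide acts under acetic acid buffering at 0 °C before a thiosulfate quench.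

**Compound list**
1 | 1-tricosanol | CCCCCCCCCCCCCCCCCCCCCCCO | starting material
2 | 1-bromotricosane | CCCCCCCCCCCCCCCCCCCCCCCBr | intermediate
3 | tricosyllithium | [Li]CCCCCCCCCCCCCCCCCCCCCCC | intermediate
4 | 1-fluoro-3,5-dimethoxybenzene | COc1cc(F)cc(OC)c1 | starting material
5 | (2-fluoro-4,6-dimethoxyphenyl)lithium (not isolated) | [Li]c1c(F)cc(OC)cc1OC | intermediate
6 | 3,5-dimethoxybenzyne, 1,2-didehydro-3,5-dimethoxybenzene (not isolated) | COC1=CC(OC)=CC#C1 | intermediate
7 | (2,4-dimethoxy-6-tricosylphenyl)lithium (not isolated) | [Li]c1c(OC)cc(OC)cc1CCCCCCCCCCCCCCCCCCCCCCC | intermediate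
8 | dimethyl (2,4-dimethoxy-6-tricosylphenyl)boronate (not isolated) | COB(OC)c1c(OC)cc(OC)cc1CCCCCCCCCCCCCCCCCCCCCCC | intermediate
9 | 2,4-dimethoxy-6-tricosylphenol | CCCCCCCCCCCCCCCCCCCCCCCc1cc(OC)cc(OC)c1O | target

Total step count: 3. Longest linear sequence: 3 (1 → 2 → 3 → 9; arene 4 enters in step 3).

**Steps most likely to fail**

Step 3. Metalation of 4 could occur between the two methoxy groups instead of beside fluorine, or the aryne could be captured by aryllithiums 5 and 7 instead of by 3, so that little 7 would form. The fallback avoids the aryne and sets out from 3. Transmetalation with ZnCl2 should give tricosylzinc chloride (F1). Negishi coupling of F1 with commercial 1-bromo-3,5-dimethoxybenzene (PdCl2(dppf) cat., THF, 50 °C) should give 1,3-dimethoxy-5-tricosylbenzene (F2). NBS in CH2Cl2/MeCN at 0 °C should brominate F2 para to one methoxy group and ortho to the chain, giving 2-bromo-1,5-dimethoxy-3-tricosylbenzene (F3). Bromine–lithium exchange on F3 with n-BuLi in THF at −78 °C should then deliver aryllithium 7, where the route is rejoined before the borate is added.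

Step 2. Wurtz homocoupling at the lithium surface and sluggish reaction of the waxy bromide could leave a weak, halide-laden reagent. The fallback needs no C23 organometallic and sets out from 4. The same lithiation of 4 with n-BuLi and aryne generation (THF, −78 °C → rt), with commercial allylmagnesium bromide as the carbon nucleophile, should give (2-allyl-4,6-dimethoxyphenyl)magnesium bromide (F4). Borylation of F4 with B(OMe)3 should give dimethyl (2-allyl-4,6-dimethoxyphenyl)boronate (F5), and oxidation of F5 (AcOH, 30% H2O2, 0 °C) should give 2-allyl-4,6-dimethoxyphenol (F6). Cross-metathesis of F6 with commercial 1-docosene (second-generation Grubbs catalyst RuCl2(=CHPh)(PCy3)(H2IMes), CH2Cl2, 40 °C) should give 2,4-dimethoxy-6-[(E)-tricos-2-en-1-yl]phenol (F7) beside its Z isomer 2,4-dimethoxy-6-[(Z)-tricos-2-en-1-yl]phenol (F8). Hydrogenation of the mixture of F7 and F8 (H2, Pd/C, EtOAc) should come back to the route at 9.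

Step 1. Conversion could stay incomplete because the waxy alcohol remains out of solution at the temperature the phosphonium chemistry tolerates, and phosphine oxide could be carried into the metalation. The fallback sets out from 1. Mesylation (MsCl, Et3N, THF, 40 °C) should give tricosyl methanesulfonate (F9), and displacement of the mesylate group of F9 with LiBr in refluxing butanone should return to the route at 2.

**Further compounds**
F1 | step 3 | tricosylzinc chloride | Cl[Zn]CCCCCCCCCCCCCCCCCCCCCCC
F2 | step 3 | 1,3-dimethoxy-5-tricosylbenzene | CCCCCCCCCCCCCCCCCCCCCCCc1cc(OC)cc(OC)c1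
F3 | step 3 | 2-bromo-1,5-dimethoxy-3-tricosylbenzene | CCCCCCCCCCCCCCCCCCCCCCCc1cc(OC)cc(OC)c1Br
F4 | step 2 | (2-allyl-4,6-dimethoxyphenyl)magnesium bromide | Br[Mg]c1c(OC)cc(OC)cc1CC=C
F5 | step 2 | dimethyl (2-allyl-4,6-dimethoxyphenyl)boronate | COB(OC)c1c(OC)cc(OC)cc1CC=C
F6 | step 2 | 2-allyl-4,6-dimethoxyphenol | C=CCc1cc(OC)cc(OC)c1O
F7 | step 2 | 2,4-dimethoxy-6-[(E)-tricos-2-en-1-yl]phenol | CCCCCCCCCCCCCCCCCCCC/C=C/Cc1cc(OC)cc(OC)c1O
F8 | step 2 | 2,4-dimethoxy-6-[(Z)-tricos-2-en-1-yl]phenol | CCCCCCCCCCCCCCCCCCCC/C=C\Cc1cc(OC)cc(OC)c1O
F9 | step 1 | tricosyl methanesulfonate | CCCCCCCCCCCCCCCCCCCCCCCOS(C)(=O)=O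
A1 | direct plan | methyl 3,5,7-trioxotriacontanoate | COC(=O)CC(=O)CC(=O)CC(=O)CCCCCCCCCCCCCCCCCCCCCCC
A2 | direct plan | methyl 2,4-dihydroxy-6-tricosylbenzoate | COC(=O)c1c(O)cc(O)cc1CCCCCCCCCCCCCCCCCCCCCCC
A3 | direct plan | methyl 2,4-dimethoxy-6-tricosylbenzoate | COC(=O)c1c(OC)cc(OC)cc1CCCCCCCCCCCCCCCCCCCCCCC
A4 | direct plan | (2,4-dimethoxy-6-tricosylphenyl)methanol | OCc1c(OC)cc(OC)cc1CCCCCCCCCCCCCCCCCCCCCCC
A5 | direct plan | 2,4-dimethoxy-6-tricosylbenzaldehyde | O=Cc1c(OC)cc(OC)cc1CCCCCCCCCCCCCCCCCCCCCCC
A6 | direct plan | 2,4-dimethoxy-6-tricosylphenyl formate | O=COc1c(OC)cc(OC)cc1CCCCCCCCCCCCCCCCCCCCCCC
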